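A one-step world has one time constant and a curve that climbs to its end. Elm, the flask we follow, climbs and then falls, so it needs at least two.

| flask | substrate | partner | protic impurity | free catalyst | added ligand | remark | time |
|---|---|---|---|---|---|---|---|
| elm | 1.8 M | 1.26 M | 0.36 M | 3.6 mM | 2.4 mM | the very flask that is asked about, followed so far |  |
| larch | 1.8 M | 0.63 M | 0.36 M | 3.6 mM | 2.4 mM | run made earlier |  |
| flask | 1.8 M | 1.26 M | 0.360 M | 3.6 mM | 2.4 mM |  | 3.0 min |

| run | time / s | target / % |
|---|---|---|
| elm | 10.0 | 21 |
| elm | 12.0 | 20 |
| elm | 20.0 | 16 |
| elm | 40.0 | 10 |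
| larch | 10.0 | 10 |
| larch | 15.0 | 10 |
| larch | 30.0 | 8 |
| larch | 50.0 | 1 |
| larch | 80.0 | 2 |
| larch | 120 | 1 |

(readings scatter by 1.5 percentage points)

- amount of target in percent of the substrate charged, at 40 s, 1.5 min and 3.0 min

Start with the rate. At 10.0 s, elm reads 21% of target and larch 10%, a read ratio of 2.10 on a partner charge ratio of 2.00, so the amount at that first reading goes with partner, the one charge in which the two runs differ.

Then the rate changes sign. Elm's fall from 20% at 12.0 s to 10% at 40.0 s gives 40.4 s as its fall time, the interval between two readings over the natural logarithm of their ratio. Larch, from 15.0 s to 50.0 s, gives 15.2 s, which is shorter but rough, since its low reading lies within the scatter of 1.5 percentage points of zero.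

In larch the fall then stops: its last readings average 1.33%. Our own assumption is that this floor scales with partner as the first reading did, which puts elm's floor at an estimated 2.80%. Decaying towards it with the fall time from the reading at 40 s, we reckon 4.89% at 1.5 min and 3.02% at 3.0 min.

The forecast gives 10%, 2% and 1%, lower than ours at the later points, and holds that “By 3 min only the floor remains”.

The flask gives 8.75%, 3.79% and 2.75%, and the forecast stands within the tolerance.

    substrate + partner ⇌ target (K = 0.820 M⁻¹, k = 0.120 M⁻¹ s⁻¹)
    substrate + partner ⇌ isomer of the product (K = 15.0 M⁻¹, k = 0.0580 M⁻¹ s⁻¹)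
    target + free catalyst ⇌ isomer of the product + free catalyst, rate k3*[free catalyst]*[target] forward; the back reaction follows from the equilibrium constant (k = 1.50 M⁻¹ s⁻¹)
    partner + free catalyst → spent catalyst (k = 0.0610 M⁻¹ s⁻¹)
    free catalyst + added ligand ⇌ idle complex (K = 180 M⁻¹, k = 140 M⁻¹ s⁻¹)
    partner + protic impurity → quenched reagent (k = 0.0240 M⁻¹ s⁻¹)

Reckoned the same way between 1.5 min and 3.0 min, the fall time of this flask is 281 s, longer than the 40.4 s read from the earlier elm readings, while the step from substrate and partner to target, taken by itself at 3.00 min, relaxes both ways together with a half-life of 2.76 s, far shorter than that fall time and than the 3.0 min of the run. At 3.00 min target stands at 2.75%, and that step's equilibrium constant 0.82 M⁻¹ times c(substrate) and c(partner) of the same moment gives 2.73% of the substrate charged.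

The readings stem from a simulated flask from invented constants.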